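**Retrosynthetic overview**
1. Target 21 comes from oxolane 19 by two deprotections: aminolysis of the aryl acetate, then hydrogenolysis of the two benzyl ethers.
2. 19 comes from seco-lignan 18 by disconnecting O1–C2 of the oxolane. The strategy rests on this feature: C2 is the benzylic carbon of the 3,4-dioxygenated ring A (para to an ether oxygen), O1 is the oxygen of the C5 hydroxymethyl carbon (C2–C3–C4–C5–O1), and the C3 CH2OAc of the target already caps the only other hydroxyl.
3. 18 comes from trans-lactone 11 by Weinreb opening, silylation, reduction, exchange of the aryl MOM ether for an acetate, and desilylation.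
4. 11 comes from (R)-lactone 7 and bromide 10 by trans enolate alkylation; 7 comes from vanillin 1 and dimethyl succinate 3 (Stobbe, asymmetric hydrogenation, reduction–lactonisation).
5. Ring order: a temporary γ-lactone (step 4) carries the stereochemistry and is opened in step 8; the oxolane, the only ring formed in the target, is closed last (step 14).

Key step: step 14

Remark: ring A is the catechol ring, ring B the guaiacyl ring; oxolane atoms are O1, C2 (aryl), C3 (CH2OAc), C4 (benzyl), C5.
Assumption: the (4S,5S) antipode of MOD-DIOP is taken as the one that delivers the (R)-half-ester 5; if the sense is opposite, the (4R,5R) ligand is used and nothing else changes.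

**Route**

Step 1
Reactants: 1 vanillin
Product: 2 3-methoxy-4-(methoxymethoxy)benzaldehyde
Conditions: MOMCl, i-Pr2NEt, CH2Cl2, 0 °C → rt
Reagents that add atoms: chloromethyl methyl ether, COCCl
Why: O-alkylation of the phenol gives an acetal that withstands the bases, hydrides and hydrogenation ahead and can later be removed by acid without touching benzyl ethers.

Step 2
Reactants: 2 3-methoxy-4-(methoxymethoxy)benzaldehyde; 3 dimethyl succinate
Product: 4 (E)-3-(methoxycarbonyl)-4-[3-methoxy-4-(methoxymethoxy)phenyl]but-3-enoic acid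
Conditions: NaOMe, MeOH, reflux; then cold 1 M HCl to pH 3
Reagents that add atoms: none
Why: Stobbe condensation, in which the succinate enolate adds to the aldehyde, the alkoxide lactonises onto the distal ester and E1cB opening of the paraconate gives the (E)-half-ester with the free acid on the CH2 arm.

Step 3
Reactants: 4 (E)-half-ester
Product: 5 (3R)-4-methoxy-3-[3-methoxy-4-(methoxymethoxy)benzyl]-4-oxobutanoic acid
Conditions: H2 (1 atm), [Rh(cod)Cl]2 (cat.), (4S,5S)-MOD-DIOP, Et3N, MeOH, 30 °C
Reagents that add atoms: none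
Why: Rhodium-catalysed asymmetric hydrogenation of an itaconate-type half-ester, in which the carboxylate anchors the substrate on the metal and the chiral diphosphine selects the alkene face, sets the (R) centre (later C4 of the oxolane).

Step 4
Reactants: 5 (R)-half-ester
Product: 7 (4R)-4-[3-methoxy-4-(methoxymethoxy)benzyl]oxolan-2-one, via hydroxy acid 6 (not isolated)
Conditions: KOH (1 equiv), EtOH; CaCl2, NaBH4, EtOH, −10 °C → rt; 1 M HCl to pH 2–3 (0 °C), extraction; PPTS (cat.), PhMe, 60 °C
Reagents that add atoms: none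
Why: Ca(BH4)2 reduces the methyl ester but not the potassium carboxylate, and the γ-hydroxy acid then lactonises under mild acid catalysis that spares the aryl acetal; the stereocentre is not involved.

Step 5
Reactants: 8 3,4-bis(benzyloxy)benzaldehyde
Product: 9 [3,4-bis(benzyloxy)phenyl]methanol
Conditions: NaBH4, MeOH–THF, 0 °C
Reagents that add atoms: none
Why: Borohydride reduction of an aromatic aldehyde to the benzylic alcohol, to which benzyl ethers are inert.

Step 6
Reactants: 9 [3,4-bis(benzyloxy)phenyl]methanol
Product: 10 4-(bromomethyl)-1,2-bis(benzyloxy)benzene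
Conditions: PBr3, Et2O, 0 °C
Reagents that add atoms: phosphorus tribromide, BrP(Br)Br
Why: The benzylic alcohol is activated as a phosphite ester and displaced by bromide (SN2).

Step 7
Reactants: 7 (R)-lactone; 10 benzylic bromide
Product: 11 (3R,4R)-3-[3,4-bis(benzyloxy)benzyl]-4-[3-methoxy-4-(methoxymethoxy)benzyl]oxolan-2-one
Conditions: LiN(SiMe3)2, THF, −78 °C; then 10, DMPU, −78 → −30 °C
Reagents that add atoms: none
Why: Lactone enolate alkylation occurs on the face anti to the C4 benzyl group, as is general for β-substituted γ-butyrolactones, giving the trans lactone and setting the (R) centre that becomes C3 of the oxolane.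

Step 8
Reactants: 11 trans-lactone
Product: 12 (2R,3R)-2-[3,4-bis(benzyloxy)benzyl]-4-hydroxy-N-methoxy-3-[3-methoxy-4-(methoxymethoxy)benzyl]-N-methylbutanamide
Conditions: MeNH(OMe)·HCl, i-PrMgCl, THF, −20 → 0 °C; aq. NH4Cl; crude used at once
Reagents that add atoms: N,O-dimethylhydroxylamine hydrochloride, CNOC.Cl
Why: Weinreb amide formation by acyl substitution with the chloromagnesium amide opens the lactone and frees only the hydroxymethyl oxygen that will become O1; the low temperature protects the α-centre.

Step 9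
Reactants: 12 hydroxy amide
Product: 13 (2R,3R)-2-[3,4-bis(benzyloxy)benzyl]-4-[(tert-butyldiphenylsilyl)oxy]-N-methoxy-3-[3-methoxy-4-(methoxymethoxy)benzyl]-N-methylbutanamide
Conditions: TBDPSCl, imidazole, DMF, 0 °C → rt
Reagents that add atoms: tert-butyl(chloro)diphenylsilane, CC(C)(C)[Si](Cl)(c1ccccc1)c1ccccc1
Why: Silylation of the primary alcohol stops relactonisation and marks this oxygen as the later ring oxygen; the bulky silyl group is chosen because it survives the acid of step 11.

Step 10
Reactants: 13 silylated amide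
Product: 15 (2R,3R)-2-[3,4-bis(benzyloxy)benzyl]-4-[(tert-butyldiphenylsilyl)oxy]-3-[3-methoxy-4-(methoxymethoxy)benzyl]butan-1-ol, via aldehyde 14 (not isolated)
Conditions: i-Bu2AlH, THF, −78 °C; then MeOH, NaBH4, −78 → 0 °C; aq. potassium sodium tartrate
Reagents that add atoms: none
Why: Hydride addition to the Weinreb amide stops at the chelated tetrahedral intermediate, which releases the aldehyde on methanol quench, and borohydride reduces it at once, before the α-centre can epimerise.

Step 11
Reactants: 15 primary alcohol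
Product: 16 (2R,3R)-2-[3,4-bis(benzyloxy)benzyl]-4-[(tert-butyldiphenylsilyl)oxy]-3-(4-hydroxy-3-methoxybenzyl)butan-1-ol
Conditions: HCl (1 M in MeOH), THF, rt
Reagents that add atoms: none
Why: Acid-catalysed acetal cleavage of the aryl MOM ether through its oxocarbenium ion, trapped by methanol, leaves the aryl benzyl ethers and the hindered primary silyl ether intact.

Step 12
Reactants: 16 phenol alcohol
Product: 17 (2R,3R)-3-(4-acetoxy-3-methoxybenzyl)-2-[3,4-bis(benzyloxy)benzyl]-4-[(tert-butyldiphenylsilyl)oxy]butyl acetate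
Conditions: Ac2O, pyridine, DMAP (cat.), CH2Cl2, 0 °C → rt
Reagents that add atoms: acetic anhydride, CC(=O)OC(C)=O
Why: DMAP-catalysed acylation esterifies the primary alcohol (the acetate of the target) and the phenol (the deactivating group needed on ring B) in one operation.

Step 13
Reactants: 17 diacetate silyl ether
Product: 18 (2R,3R)-3-(4-acetoxy-3-methoxybenzyl)-2-[3,4-bis(benzyloxy)benzyl]-4-hydroxybutyl acetate
Conditions: HF·pyridine, pyridine–THF, 0 °C → rt
Reagents that add atoms: none
Why: Fluoride cleavage of the Si–O bond under mildly acidic conditions leaves both acetates intact and avoids base-promoted acetyl migration to the liberated alcohol.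

Step 14
Reactants: 18 seco-lignan monoacetate
Product: 19 [(2S,3R,4R)-4-(4-acetoxy-3-methoxybenzyl)-2-[3,4-bis(benzyloxy)phenyl]oxolan-3-yl]methyl acetate
Conditions: DDQ (1.05 equiv), 4 Å MS, CH2Cl2, 0 °C → rt
Reagents that add atoms: none
Why: DDQ forms a charge-transfer complex with the electron-rich ring A and abstracts hydride from its benzylic CH2, giving a para-alkoxybenzyl cation (quinone-methide oxocarbenium) that the free hydroxyl captures while the hydroquinone anion takes the proton; this is the known DDQ-mediated oxidative etherification of para-alkoxybenzylic C–H bonds. The oxolane closes in a 5-exo-trig mode, O1 adding to the cationic C2 whose π bond to the aryl ring lies outside the new ring. The new C2 centre is controlled by the existing C3 centre: in the envelope transition state the aryl group sits pseudo-equatorial and anti to the C3 acetoxymethyl group (and so anti to the cis C4 benzyl group), which should give the 2,3-trans (2S) isomer. The step needs site selectivity between the two benzylic CH2 groups, and electronics secure it: ring B carries a para-acetoxy group that does not stabilise a benzylic cation, and its only ether oxygen is meta to its CH2. The same acetate tempers C6 of ring B as a Friedel–Crafts trap for the cation, and the acetate on the C3 hydroxymethyl oxygen leaves only one hydroxyl to close a ring. One equivalent of DDQ, exclusion of water and the absence of strong acid limit further oxidation at C2–H, benzylic alcohol formation and re-ionisation of the product.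

Step 15
Reactants: 19 oxolane diacetate
Product: 20 [(2S,3R,4R)-2-[3,4-bis(benzyloxy)phenyl]-4-(4-hydroxy-3-methoxybenzyl)oxolan-3-yl]methyl acetate
Conditions: pyrrolidine (3 equiv), CH2Cl2, 0 °C → rt
Reagents that add atoms: none
Why: Aminolysis of the phenyl ester is much faster than that of the primary alkyl acetate because phenoxide is the better leaving group, so only the aryl acetate is removed.

Step 16
Reactants: 20 dibenzyl ether
Product: 21 [(2S,3R,4R)-2-(3,4-dihydroxyphenyl)-4-(4-hydroxy-3-methoxybenzyl)oxolan-3-yl]methyl acetate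
Conditions: H2 (1 atm), Pd/C (10 wt %), EtOAc, rt, stopped at full debenzylation
Reagents that add atoms: none
Why: Heterogeneous hydrogenolysis cleaves the two aryl benzyl ethers quickly, whereas the benzylic C2–O1 bond of the oxolane reacts much more slowly in a neutral aprotic solvent; no stereocentre is touched.

**Compound list**
1 | vanillin | COc1cc(C=O)ccc1O | starting material
2 | 3-methoxy-4-(methoxymethoxy)benzaldehyde | COCOc1ccc(C=O)cc1OC | intermediate
3 | dimethyl succinate | COC(=O)CCC(=O)OC | starting material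
4 | (E)-3-(methoxycarbonyl)-4-[3-methoxy-4-(methoxymethoxy)phenyl]but-3-enoic acid | COC(=O)/C(=C/c1ccc(OCOC)c(OC)c1)CC(=O)O | intermediate
5 | (3R)-4-methoxy-3-[3-methoxy-4-(methoxymethoxy)benzyl]-4-oxobutanoic acid | OC(=O)C[C@H](C(=O)OC)Cc1ccc(OCOC)c(OC)c1 | intermediate
6 | (3R)-3-(hydroxymethyl)-4-[3-methoxy-4-(methoxymethoxy)phenyl]butanoic acid (not isolated) | OC(=O)C[C@H](CO)Cc1ccc(OCOC)c(OC)c1 | intermediate
7 | (4R)-4-[3-methoxy-4-(methoxymethoxy)benzyl]oxolan-2-one | O=C1C[C@H](CO1)Cc1ccc(OCOC)c(OC)c1 | intermediate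
8 | 3,4-bis(benzyloxy)benzaldehyde | O=Cc1ccc(OCc2ccccc2)c(OCc2ccccc2)c1 | starting material
9 | [3,4-bis(benzyloxy)phenyl]methanol | OCc1ccc(OCc2ccccc2)c(OCc2ccccc2)c1 | intermediate
10 | 4-(bromomethyl)-1,2-bis(benzyloxy)benzene | BrCc1ccc(OCc2ccccc2)c(OCc2ccccc2)c1 | intermediate
11 | (3R,4R)-3-[3,4-bis(benzyloxy)benzyl]-4-[3-methoxy-4-(methoxymethoxy)benzyl]oxolan-2-one | O=C1[C@H](Cc2ccc(OCc3ccccc3)c(OCc3ccccc3)c2)[C@H](CO1)Cc1ccc(OCOC)c(OC)c1 | intermediate
12 | (2R,3R)-2-[3,4-bis(benzyloxy)benzyl]-4-hydroxy-N-methoxy-3-[3-methoxy-4-(methoxymethoxy)benzyl]-N-methylbutanamide | CON(C)C(=O)[C@H](Cc1ccc(OCc2ccccc2)c(OCc2ccccc2)c1)[C@H](CO)Cc1ccc(OCOC)c(OC)c1 | intermediate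
13 | (2R,3R)-2-[3,4-bis(benzyloxy)benzyl]-4-[(tert-butyldiphenylsilyl)oxy]-N-methoxy-3-[3-methoxy-4-(methoxymethoxy)benzyl]-N-methylbutanamide | CON(C)C(=O)[C@H](Cc1ccc(OCc2ccccc2)c(OCc2ccccc2)c1)[C@H](CO[Si](c1ccccc1)(c1ccccc1)C(C)(C)C)Cc1ccc(OCOC)c(OC)c1 | intermediate
14 | (2R,3R)-2-[3,4-bis(benzyloxy)benzyl]-4-[(tert-butyldiphenylsilyl)oxy]-3-[3-methoxy-4-(methoxymethoxy)benzyl]butanal (not isolated) | O=C[C@H](Cc1ccc(OCc2ccccc2)c(OCc2ccccc2)c1)[C@H](CO[Si](c1ccccc1)(c1ccccc1)C(C)(C)C)Cc1ccc(OCOC)c(OC)c1 | intermediate
15 | (2R,3R)-2-[3,4-bis(benzyloxy)benzyl]-4-[(tert-butyldiphenylsilyl)oxy]-3-[3-methoxy-4-(methoxymethoxy)benzyl]butan-1-ol | OC[C@H](Cc1ccc(OCc2ccccc2)c(OCc2ccccc2)c1)[C@H](CO[Si](c1ccccc1)(c1ccccc1)C(C)(C)C)Cc1ccc(OCOC)c(OC)c1 | intermediate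
16 | (2R,3R)-2-[3,4-bis(benzyloxy)benzyl]-4-[(tert-butyldiphenylsilyl)oxy]-3-(4-hydroxy-3-methoxybenzyl)butan-1-ol | OC[C@H](Cc1ccc(OCc2ccccc2)c(OCc2ccccc2)c1)[C@H](CO[Si](c1ccccc1)(c1ccccc1)C(C)(C)C)Cc1ccc(O)c(OC)c1 | intermediate
17 | (2R,3R)-3-(4-acetoxy-3-methoxybenzyl)-2-[3,4-bis(benzyloxy)benzyl]-4-[(tert-butyldiphenylsilyl)oxy]butyl acetate | CC(=O)OC[C@H](Cc1ccc(OCc2ccccc2)c(OCc2ccccc2)c1)[C@H](CO[Si](c1ccccc1)(c1ccccc1)C(C)(C)C)Cc1ccc(OC(C)=O)c(OC)c1 | intermediate
18 | (2R,3R)-3-(4-acetoxy-3-methoxybenzyl)-2-[3,4-bis(benzyloxy)benzyl]-4-hydroxybutyl acetate | CC(=O)OC[C@H](Cc1ccc(OCc2ccccc2)c(OCc2ccccc2)c1)[C@H](CO)Cc1ccc(OC(C)=O)c(OC)c1 | intermediate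
19 | [(2S,3R,4R)-4-(4-acetoxy-3-methoxybenzyl)-2-[3,4-bis(benzyloxy)phenyl]oxolan-3-yl]methyl acetate | COc1cc(C[C@H]2CO[C@H](c3ccc(OCc4ccccc4)c(OCc4ccccc4)c3)[C@H]2COC(C)=O)ccc1OC(C)=O | intermediate
20 | [(2S,3R,4R)-2-[3,4-bis(benzyloxy)phenyl]-4-(4-hydroxy-3-methoxybenzyl)oxolan-3-yl]methyl acetate | COc1cc(C[C@H]2CO[C@H](c3ccc(OCc4ccccc4)c(OCc4ccccc4)c3)[C@H]2COC(C)=O)ccc1O | intermediate
21 | [(2S,3R,4R)-2-(3,4-dihydroxyphenyl)-4-(4-hydroxy-3-methoxybenzyl)oxolan-3-yl]methyl acetate | COc1cc(C[C@H]2CO[C@H](c3ccc(O)c(O)c3)[C@H]2COC(C)=O)ccc1O | target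

**Step count**
Total: 16 steps. Longest linear sequence: 14 steps (steps 1–4 and 7–16, from vanillin); steps 5 and 6 form the two-step side branch.

**Steps most likely to fail**

1. Step 14 (key step). Possible failures are a second hydride abstraction at the new C2–H of the product, oxidation at a benzyl ether methylene, capture of the cation by C6 of ring B instead of by oxygen, or insufficient preference for the 2,3-trans closure. The fallback makes the same O1–C2 bond by ionising a benzylic alcohol instead of oxidising a C–H bond. It sets out from lactone 7 and aldehyde 8 and returns at 19. The lithium enolate of 7 (LiN(SiMe3)2, THF, −78 °C) is added to 8 in an aldol reaction to give the trans lactone (3S,4R)-3-{[3,4-bis(benzyloxy)phenyl](hydroxy)methyl}-4-[3-methoxy-4-(methoxymethoxy)benzyl]oxolan-2-one F1 as a mixture of carbinol epimers, which does not matter because that centre is ionised later. LiAlH4 in THF at 0 °C reduces it to the triol (2R,3R)-2-{[3,4-bis(benzyloxy)phenyl](hydroxy)methyl}-3-[3-methoxy-4-(methoxymethoxy)benzyl]butane-1,4-diol F2. Brief treatment with dilute HCl in MeOH–THF at room temperature ionises the benzylic alcohol, closes the oxolane through the only hydroxyl that can form a five-membered ring (thermodynamic 2,3-trans) and removes the aryl acetal, giving [(2S,3R,4R)-2-[3,4-bis(benzyloxy)phenyl]-4-(4-hydroxy-3-methoxybenzyl)oxolan-3-yl]methanol F3. The acid exposure is kept short so that the cation is not diverted to the aryltetralin. Ac2O, pyridine and DMAP then acetylate both the primary alcohol and the phenol to give 19.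

2. Step 16. The risk is competing hydrogenolysis of the benzylic C2–O1 bond, which would open the oxolane to the seco-lignan after or alongside debenzylation. The fallback replaces reduction by Lewis-acid dealkylation. It sets out from 20 and returns at 21: BCl3 with pentamethylbenzene as benzyl-cation scavenger in CH2Cl2 at −78 °C, then methanol quench at low temperature. Aryl benzyl ethers are cleaved within minutes under these conditions, and the acetate and the free phenol tolerate them. The low temperature and short time are chosen to keep the oxolane from ionising at C2. No new compound arises on this path (F0).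

3. Step 3. The risk is insufficient enantiofacial selectivity in the hydrogenation, which would lower the optical purity of every later compound. The fallback replaces asymmetric catalysis by resolution. It sets out from 4 and returns at 5. Hydrogenation of 4 over Pd/C (H2, MeOH; no benzyl ether is present at this stage) gives racemic 4-methoxy-3-[3-methoxy-4-(methoxymethoxy)benzyl]-4-oxobutanoic acid F4. Fractional crystallisation with the enantiomer of 1-phenylethylamine that makes the salt of the (R)-acid the less soluble one is expected to give 1-phenylethylammonium (3R)-4-methoxy-3-[3-methoxy-4-(methoxymethoxy)benzyl]-4-oxobutanoate F5. Cold dilute acid liberates 5.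

**Further compounds**
F1 | step 14 | (3S,4R)-3-{[3,4-bis(benzyloxy)phenyl](hydroxy)methyl}-4-[3-methoxy-4-(methoxymethoxy)benzyl]oxolan-2-one | O=C1[C@H](C(O)c2ccc(OCc3ccccc3)c(OCc3ccccc3)c2)[C@H](CO1)Cc1ccc(OCOC)c(OC)c1
F2 | step 14 | (2R,3R)-2-{[3,4-bis(benzyloxy)phenyl](hydroxy)methyl}-3-[3-methoxy-4-(methoxymethoxy)benzyl]butane-1,4-diol | OC[C@H](C(O)c1ccc(OCc2ccccc2)c(OCc2ccccc2)c1)[C@H](CO)Cc1ccc(OCOC)c(OC)c1
F3 | step 14 | [(2S,3R,4R)-2-[3,4-bis(benzyloxy)phenyl]-4-(4-hydroxy-3-methoxybenzyl)oxolan-3-yl]methanol | COc1cc(C[C@H]2CO[C@H](c3ccc(OCc4ccccc4)c(OCc4ccccc4)c3)[C@H]2CO)ccc1O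
F0 | step 16 | none | none
F4 | step 3 | racemic 4-methoxy-3-[3-methoxy-4-(methoxymethoxy)benzyl]-4-oxobutanoic acid | OC(=O)CC(C(=O)OC)Cc1ccc(OCOC)c(OC)c1
F5 | step 3 | 1-phenylethylammonium (3R)-4-methoxy-3-[3-methoxy-4-(methoxymethoxy)benzyl]-4-oxobutanoate (amine stereocentre left unspecified in the SMILES) | [O-]C(=O)C[C@H](C(=O)OC)Cc1ccc(OCOC)c(OC)c1.CC([NH3+])c1ccccc1
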